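**The doubt.** If a molecule of starting material in the flask has a steady chance per minute of becoming target, one number tells its fate. So lay out the flasks and look for that number.

the same everywhere: free catalyst 20 mM

| run | starting material | reagent | remark | time |
|---|---|---|---|---|
| summer | 0.20 M (fed, over 3.0 min) | 1.2 M | run made earlier |  |
| Tuesday's | 0.40 M (fed, over 3.0 min) | 1.20 M |  | 3.0 min |
| Monday's | 0.40 M | 1.20 M | everything together at the start | 1.0 min |

summer run (percent of the starting material charged): time / s: target / % = 10.0: 0.3; 15.0: 0.4; 20.0: 0.3; 30.0: 1.3; 40.0: 2.5

(scatter of a reading: 0.3 percentage points)

- percentages count the whole charge, also what has not yet gone in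

- the winner by amount of target, in percent of the starting material charged; "neither" if no more than 2 percentage points parts them (Tuesday's / Monday's / neither)
- how much target is there at the end, in percent of the starting material charged: Tuesday's
- how much target is there at the end, in percent of the starting material charged: Monday's

**One chance.** During the summer feed the amount present grows evenly with time, so the fraction of the charge turned to target is the chance times time squared, over twice the dosing time. The reading at 40.0 s then gives 0.337 min⁻¹ for the conversion chance: the fraction of the starting material present that turns per minute, with reagent and catalyst held (a pseudo-first-order constant).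

**First objection.** That reading scatters by 0.3 percentage points, so test the one at 30.0 s. It gives 0.312 min⁻¹, near enough to keep the number.

**Two molecules.** Follow one in Monday's flask: it sits there for 1.0 min, so its chance of having turned is 28.6 %. One in Tuesday's flask enters at a random moment of the feed, so average the same chance over the feed, which gives 37.1 %.

**Second objection.** Now doubt the catalyst: its pace in the summer run, read from the last two readings, was 0.720 min⁻¹ turns per catalyst. Monday's flask asks 6.75 min⁻¹ at its start, and Tuesday's asks 4.24 min⁻¹ at its end, so Monday's demand is the higher. Suppose the catalyst just manages Tuesday's demand: Monday's flask then reaches 21.2 %. Expect Monday's between that and 28.6 %, and Tuesday's a little under 37.1 %. So commit to Tuesday's as the winner, whose figure stands above Monday's upper one.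

**The result.** The forecast names Tuesday's, with 36 % for Tuesday's and 27 % for Monday's: “Tuesday's wins because it runs three times longer”. The flasks give Tuesday's as winner, 32.7 % for Tuesday's and 17.3 % for Monday's, which lies under even my 21.2 %.

    catalyst intermediate D → free catalyst + target (k = 1.80 s⁻¹)
    catalyst intermediate B ⇌ catalyst intermediate C (K = 77.0, k = 0.220 s⁻¹)
    free catalyst + by-product ⇌ idle complex (K = 32.0 M⁻¹, k = 0.0530 M⁻¹ s⁻¹)
    catalyst intermediate C ⇌ by-product + catalyst intermediate D (K = 2.90 M, k = 3.10 s⁻¹)
    starting material + catalyst intermediate A → catalyst intermediate B (k = 0.510 M⁻¹ s⁻¹)
    reagent + free catalyst → catalyst intermediate A (k = 0.180 M⁻¹ s⁻¹)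

**What stood.** Monday's flask at its end, 1.00 min, kept 81 % of its starting material, a conversion chance of 0.210 min⁻¹, less than the summer's 0.337 min⁻¹, and the same flask read at 4.0 min, with 42 % left, gives 0.218 min⁻¹. In Monday's flask catalyst intermediate A has a half-life of 0.070 min on its step with starting material at 1.00 min, against 0.053 min for catalyst intermediate B on its forward step at 0.440 min, and at 1.00 min the catalyst stands at 35.4 % as catalyst intermediate A and 27.0 % as catalyst intermediate B.

The runs stem from a simulated flask with made-up constants, and the scatter is random.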